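In a one-step world product would rise in step with time from the start, but from 10.0 min to 20.0 min the south-east run grows 3.27-fold while time grows 2-fold. Early product therefore runs nearer the square of time, an induction period.

| flask | substrate | temperature | remark | time |
|---|---|---|---|---|
| south-east | 15 mM | 44 °C | run made earlier |  |
| south-west | 33 mM | 52 °C | run made earlier |  |
| autumn | 22 mM | 55 °C |  | 30 min |
| dawn | 22 mM | 40 °C |  | 30 min |

| run | time / min | product / % |
|---|---|---|
| south-east | 10.0 | 2.2 |
| south-east | 20.0 | 7.2 |
| south-east | 30.0 | 13.6 |
| south-east | 40.0 | 21.3 |
| south-east | 50.0 | 25.3 |
| south-west | 6.00 | 4.4 |
| south-west | 12.0 | 13.2 |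
| south-west | 20.0 | 24.2 |
| south-west | 25.0 | 28.8 |
| south-west | 30.0 | 32.8 |

(scatter of a reading: 1 percentage point)

* which flask leads in amount of product, in percent of the substrate charged ("all alike" within 1.5 percentage points) (autumn / dawn / all alike)
* how much product is there at the end, in percent of the substrate charged: autumn
* how much product is there at the end, in percent of the substrate charged: dawn

- the numbers in the tables scatter with a standard deviation of 1 percentage point
- a reading or a percentage of product counts all its forms, free or not

Charge looks a minor number: the runs at 15 mM and 33 mM trace one curve on a stretched time axis within their scatter, though charge and temperature moved together there. Time enters early product squared, but it is given exactly. The stretch with temperature has to be known well: dawn lies half a run-to-run gap below south-east, so a relative error in the stretch passes one to one into dawn's product.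

The number is 2.50, the clock ratio: the factor by which the time to equal product shrinks from the south-east run to the south-west run, charge and temperature changing together (time–temperature superposition). It is read from 13.6% at 30.0 min against 13.2% at 12.0 min, and the later pair, 25.3% against 24.2%, gives the same ratio.

Taken as geometric in temperature, it makes dawn's time worth 19.0 min at south-east, and the square law from the reading at 20.0 min gives 6.48%. Autumn's time is worth 42.3 min on south-west, past its last reading, and the first-order tail of its last readings gives 42.1%.

The forecast, holding that “First order after a lag fits well”, names autumn as leader, with 43% (34% to 50%) for autumn and 9% (6% to 13%) for dawn, both figures above this reckoning's.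

The flasks give autumn the lead: autumn holds 36.2% of product, bound forms counted, below the tail's figure, and dawn 6.28% against the 6.48% of the square law.

    substrate → intermediate (k = 0.0130 /min, Ea = 102 kJ/mol)
    intermediate ⇌ product (K = 0.870, k = 0.0160 /min, Ea = 98.0 kJ/mol, ΔH = −7.00 kJ/mol)
    substrate + product ⇌ idle adduct, settled at all times (K = 1700 /M, ΔH = −45.0 kJ/mol)
    2 substrate → homo dimer (k = 0.260 /M/min, Ea = 64.0 kJ/mol)
    (constants at 40 °C)

A flask like autumn kept at 30 °C has a clock worth 6.04 min at south-east, earlier than the first reading of that run, and the square law gives 0.656%. That flask holds 0.652% of product at 30.0 min.

(The runs are calculated with constants of no real substance; noise was put on by code.)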